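**Assumption (one line):** I take the target to be the (1S,2R) erythro 8-O-4′ neolignan. The ring-free acyclic skeleton means no rings are formed; all three aromatic rings are already present in the starting materials.

## Retrosynthetic overview
- The target is a 1-aryl-2-aryloxypropan-1-ol, and the two adjacent stereocenters come from one reduction. C1–OH is set by ketone reduction, and C2 is set by dynamic kinetic resolution (DKR) of the epimerizable α-aryloxy ketone **4**.
- Disconnect C1–H/O to the racemic α-aryloxy ketone **4** (Ru-catalysed asymmetric transfer hydrogenation with DKR).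
- Disconnect the aryl ether C2–O to the α-bromoketone **2** plus dihydroconiferyl alcohol **3** (SN2 with the phenoxide).
- Disconnect the C–Br bond to 3′,4′,5′-trimethoxypropiophenone **1**, which is commercial.

## Route

**Step 1**
Reactants: **1** 3′,4′,5′-trimethoxypropiophenone
Product: **2** (±)-2-bromo-1-(3,4,5-trimethoxyphenyl)propan-1-one
Conditions: CuBr₂, EtOAc/CHCl₃ (1:1), reflux
Reagents that add atoms: copper(II) bromide, Br[Cu]Br (supplies Br)
Why: CuBr₂ brominates the enolizable ketone selectively at the α-carbon (enol-mediated α-bromination) and avoids the ring bromination that Br₂ could cause on the electron-rich arene. The new C2 stereocenter is racemic, which is acceptable because it is epimerized in step 3.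

**Step 2**
Reactants: **2** and **3** 4-(3-hydroxypropyl)-2-methoxyphenol (dihydroconiferyl alcohol)
Product: **4** (±)-2-[4-(3-hydroxypropyl)-2-methoxyphenoxy]-1-(3,4,5-trimethoxyphenyl)propan-1-one
Conditions: K₂CO₃, acetone, 55 °C
Reagents that add atoms: none
Why: Williamson-type SN2 at the activated secondary α-bromoketone. The phenol (pKa ≈ 10) is deprotonated by K₂CO₃ far more readily than the primary alcohol, so only the aryl ether forms and the alcohol needs no protection. The product is racemic at C2.

**Step 3**
Reactants: **4**
Product: **5** target, (1S,2R)-2-[4-(3-hydroxypropyl)-2-methoxyphenoxy]-1-(3,4,5-trimethoxyphenyl)propan-1-ol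
Conditions: RuCl[(R,R)-TsDPEN](p-cymene) (1–2 mol %), HCOOH/Et₃N (5:2), CH₂Cl₂, 30 °C
Reagents that add atoms: none (formate only supplies hydrogen)
Why: Noyori–Ikariya asymmetric transfer hydrogenation combined with DKR. Et₃N epimerizes the acidic α-aryloxy C2–H faster than reduction occurs, and the chiral Ru–H reduces one ketone enantiomer faster than the other. The (R,R)-ligand delivers hydride to the face that gives 1S, and the matched C2 epimer reacts so that the erythro (1S,2R) isomer forms. The primary alcohol and the aryl ethers are inert under these conditions. I have assumed, not verified, that the (R,R)-catalyst gives this diastereomer; dr and ee should be confirmed by chiral HPLC and NMR, and the ligand enantiomer chosen to match.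

## Check against the target SMILES
- By CIP analysis, the target SMILES is C1 = S (benzylic carbinol) and C2 = R (OAr carbon), which is erythro.
- It contains a 3,4,5-trimethoxyphenyl group, a CH(OH)–CH(CH₃)–O linkage, and a guaiacyl ether bearing a para 3-hydroxypropyl chain.
- Atom count: **1** (C₁₂H₁₆O₄) gives **2** (C₁₂H₁₅BrO₄). Adding **3** (C₁₀H₁₄O₃) and losing HBr gives **4** (C₂₂H₂₈O₇). Adding H₂ gives **5** (C₂₂H₃₀O₇), which is the target.
- Both stereocenters are set only in step 3, and no later step touches them.

## Compound list
1 | 3′,4′,5′-trimethoxypropiophenone | CCC(=O)c1cc(OC)c(OC)c(OC)c1 | starting material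
2 | (±)-2-bromo-1-(3,4,5-trimethoxyphenyl)propan-1-one | CC(Br)C(=O)c1cc(OC)c(OC)c(OC)c1 | intermediate
3 | 4-(3-hydroxypropyl)-2-methoxyphenol | COc1cc(CCCO)ccc1O | starting material
4 | (±)-2-[4-(3-hydroxypropyl)-2-methoxyphenoxy]-1-(3,4,5-trimethoxyphenyl)propan-1-one | CC(Oc1ccc(CCCO)cc1OC)C(=O)c1cc(OC)c(OC)c(OC)c1 | intermediate
5 | (1S,2R)-2-[4-(3-hydroxypropyl)-2-methoxyphenoxy]-1-(3,4,5-trimethoxyphenyl)propan-1-ol | COc1cc(CCCO)ccc1O[C@H](C)[C@@H](O)c1cc(OC)c(OC)c(OC)c1 | target

## Totals
Total steps: 3. Longest linear sequence: 3.

## Three steps most likely to fail
1. **Step 3 (DKR-ATH selectivity):** the dr or ee may be poor, or the wrong diastereomer may dominate.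
   - Fallback: change to a biocatalytic ketone-reductase (KRED) DKR screen on **4**.
   - Second fallback: a chiral-pool route. Mitsunobu of ethyl (S)-lactate with a protected phenol gives the (R)-aryloxy ester, then the Weinreb amide, then ArMgBr to the ketone, then a diastereoselective hydride reduction.
2. **Step 1 (bromination):** ring bromination or dibromination can occur on the electron-rich arene.
   - Fallback: build **2** directly by adding 3,4,5-trimethoxyphenylmagnesium bromide to the Weinreb amide of 2-bromopropionic acid, with no enol bromination.
3. **Step 2 (etherification):** the hindered secondary α-bromoketone may eliminate or undergo Favorskii-type side reactions under basic conditions.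
   - Fallback: use an epoxide route. Wittig olefination of 3,4,5-trimethoxybenzaldehyde gives the (E)-propenylarene, Shi asymmetric epoxidation gives the trans-epoxide, and phenoxide opening at C2 gives the erythro product. The main risk there is benzylic-versus-C2 regioselectivity.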